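**Retrosynthetic overview**
1. The depside C–O bond is cut last: target 13 comes from benzyl ether 12, made by carbodiimide esterification of acid 11 with phenol 10.
2. Both halves come from one intermediate, methyl 4-(benzyloxy)-2-hydroxy-6-propylbenzoate 8: O-methylation then debenzylation gives 10, saponification gives 11.
3. Key C–C disconnection: the aryl–CH2 bond of 8, from aryl triflate 3 and propanal. Propanal is used as a propyl carbanion equivalent through its N–H hydrazone (nickel catalysis, loss of N2), so two carbons that are both normally electrophilic are joined.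
4. Triflate 3 comes from methyl 2,4,6-trihydroxybenzoate 1 by 4-O-benzylation and mono-triflation.
5. No ring is formed: both benzene rings are carried over intact from 1.

Assumption: the target has no stereocentre, so it is one achiral compound and no stereocontrol is needed.

**Route**

Step 1
Reactants: 1 methyl 2,4,6-trihydroxybenzoate
Product: 2 methyl 4-(benzyloxy)-2,6-dihydroxybenzoate
Conditions: BnBr (1.0 equiv), K2CO3 (1.1 equiv), DMF, 0 °C to rt
Reagents that add atoms: benzyl bromide, BrCc1ccccc1
Why: Williamson etherification, in which the 4-OH is the only hydroxyl not hydrogen-bonded to the ester carbonyl and the most acidic, so one equivalent of base and benzyl bromide alkylates it selectively.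

Step 2
Reactants: 2 methyl 4-(benzyloxy)-2,6-dihydroxybenzoate
Product: 3 methyl 4-(benzyloxy)-2-hydroxy-6-(trifluoromethanesulfonyloxy)benzoate
Conditions: Tf2O (1.05 equiv), pyridine (3 equiv), CH2Cl2, −78 to 0 °C
Reagents that add atoms: trifluoromethanesulfonic anhydride, O=S(=O)(OS(=O)(=O)C(F)(F)F)C(F)(F)F
Why: O-triflation of one of two equivalent phenols, which stops at the mono-triflate because the remaining hydroxyl is then held in a strong hydrogen bond to the ester on a ring that has become electron-poor.

Step 3
Reactants: 3 methyl 4-(benzyloxy)-2-hydroxy-6-(trifluoromethanesulfonyloxy)benzoate; 4 propanal; 5 hydrazine monohydrate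
Product: 8 methyl 4-(benzyloxy)-2-hydroxy-6-propylbenzoate, via propanal hydrazone 6 (not isolated), via benzylic diazene 7 (not isolated)
Conditions: 4 (2.0 equiv), N2H4·H2O (2.0 equiv), THF, rt, 1 h, dried over Na2SO4; then 3, Ni(cod)2 (10 mol%), PMe3 (40 mol%), K3PO4 (3 equiv), DBU (20 mol%), THF, 80 °C, sealed tube
Reagents that add atoms: propanal, CCC=O
Why: Nickel-catalysed cross-coupling of an aryl triflate with an N–H hydrazone (carbonyl polarity reversal with Wolff–Kishner-type loss of N2), in which zerovalent nickel inserts into the C–OTf bond, the deprotonated hydrazone delivers its carbon to nickel, reductive elimination gives diazene 7 and base-induced extrusion of N2 leaves the propyl group, while the phenol is carried as its potassium salt and the doubly ortho-substituted methyl ester is too hindered for hydrazinolysis.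

Step 4
Reactants: 8 methyl 4-(benzyloxy)-2-hydroxy-6-propylbenzoate
Product: 9 methyl 4-(benzyloxy)-2-methoxy-6-propylbenzoate
Conditions: MeI (1.5 equiv), K2CO3 (2 equiv), DMF, 50 °C
Reagents that add atoms: iodomethane, CI
Why: Williamson O-methylation, in which carbonate in DMF breaks the hydrogen bond of the salicylate-type phenol and the phenoxide, the only nucleophilic site in 8, is methylated.

Step 5
Reactants: 9 methyl 4-(benzyloxy)-2-methoxy-6-propylbenzoate
Product: 10 methyl 4-hydroxy-2-methoxy-6-propylbenzoate
Conditions: H2 (1 atm), 10% Pd/C, EtOAc, rt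
Reagents that add atoms: none
Why: Catalytic hydrogenolysis of the benzyl aryl ether frees the 4-OH, and the methyl ester, methyl ether and arene are inert at 1 atm and room temperature.

Step 6
Reactants: 8 methyl 4-(benzyloxy)-2-hydroxy-6-propylbenzoate
Product: 11 4-(benzyloxy)-2-hydroxy-6-propylbenzoic acid
Conditions: KOH (5 equiv), DMSO/H2O (4:1), 90 °C; then 1 M HCl, 0 °C
Reagents that add atoms: potassium hydroxide, [K+].[OH-]
Why: Saponification of a hindered salicylate ester with hot KOH in aqueous DMSO, which the benzyl ether survives, followed by cold acidification to avoid decarboxylation of the ortho-hydroxy acid.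

Step 7
Reactants: 11 4-(benzyloxy)-2-hydroxy-6-propylbenzoic acid; 10 methyl 4-hydroxy-2-methoxy-6-propylbenzoate
Product: 12 methyl 4-{[4-(benzyloxy)-2-hydroxy-6-propylbenzoyl]oxy}-2-methoxy-6-propylbenzoate
Conditions: DCC (1.2 equiv), DMAP (5 mol%), toluene, 0 °C to rt
Reagents that add atoms: none
Why: Carbodiimide (Steglich) esterification, in which the O-acylisourea of 11 acylates the single free phenol of 10 while the 2-OH of 11 is deactivated by its hydrogen bond to the acyl carbonyl, so self-esterification does not compete.

Step 8
Reactants: 12 methyl 4-{[4-(benzyloxy)-2-hydroxy-6-propylbenzoyl]oxy}-2-methoxy-6-propylbenzoate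
Product: 13 methyl 4-[(2,4-dihydroxy-6-propylbenzoyl)oxy]-2-methoxy-6-propylbenzoate
Conditions: H2 (1 atm), 10% Pd/C, EtOAc, rt
Reagents that add atoms: none
Why: Hydrogenolysis of the remaining benzyl ether under neutral conditions leaves the aryl ester bond, the methyl ester and the methyl ether untouched and gives the target.

**Compound list**
1 | methyl 2,4,6-trihydroxybenzoate | COC(=O)c1c(O)cc(O)cc1O | starting material
2 | methyl 4-(benzyloxy)-2,6-dihydroxybenzoate | COC(=O)c1c(O)cc(OCc2ccccc2)cc1O | intermediate
3 | methyl 4-(benzyloxy)-2-hydroxy-6-(trifluoromethanesulfonyloxy)benzoate | COC(=O)c1c(O)cc(OCc2ccccc2)cc1OS(=O)(=O)C(F)(F)F | intermediate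
4 | propanal | CCC=O | starting material
5 | hydrazine monohydrate | NN.O | starting material
6 | propanal hydrazone, (E)-propylidenehydrazine | CC/C=N/N | intermediate (not isolated)
7 | methyl 4-(benzyloxy)-2-(1-diazenylpropyl)-6-hydroxybenzoate, racemic and transient | COC(=O)c1c(O)cc(OCc2ccccc2)cc1C(CC)N=N | intermediate (not isolated)
8 | methyl 4-(benzyloxy)-2-hydroxy-6-propylbenzoate | COC(=O)c1c(O)cc(OCc2ccccc2)cc1CCC | intermediate
9 | methyl 4-(benzyloxy)-2-methoxy-6-propylbenzoate | COC(=O)c1c(OC)cc(OCc2ccccc2)cc1CCC | intermediate
10 | methyl 4-hydroxy-2-methoxy-6-propylbenzoate | COC(=O)c1c(OC)cc(O)cc1CCC | intermediate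
11 | 4-(benzyloxy)-2-hydroxy-6-propylbenzoic acid | OC(=O)c1c(O)cc(OCc2ccccc2)cc1CCC | intermediate
12 | methyl 4-{[4-(benzyloxy)-2-hydroxy-6-propylbenzoyl]oxy}-2-methoxy-6-propylbenzoate | CCCc1cc(OCc2ccccc2)cc(O)c1C(=O)Oc1cc(CCC)c(C(=O)OC)c(OC)c1 | intermediate
13 | methyl 4-[(2,4-dihydroxy-6-propylbenzoyl)oxy]-2-methoxy-6-propylbenzoate | CCCc1cc(O)cc(O)c1C(=O)Oc1cc(CCC)c(C(=O)OC)c(OC)c1 | target

**Step count**
Total: 8 steps. Longest linear sequence: 7 steps (steps 1, 2, 3, 4, 5, 7, 8); step 6 is a one-step branch from 8.

**Three steps most likely to fail**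

Step 3 (key coupling). The triflate carries a free phenol and an ortho ester, and the coupling has competitors: reduction of the triflate to Ar–H, S–O cleavage of the triflate by hydrazine, and slow oxidative addition on the phenoxide. The fallback sets out from 3 and uses a different masked-carbonyl carbanion, the nitronate of 1-nitropropane. Palladium-catalysed arylation (Pd2(dba)3, 2-(di-tert-butylphosphino)-2'-methylbiphenyl, Cs2CO3, DME, 60 °C) gives methyl 4-(benzyloxy)-2-hydroxy-6-(1-nitropropyl)benzoate F1 as a racemate. Radical denitration of this benzylic nitro compound (Bu3SnH, AIBN, toluene, 110 °C) then comes back to the route at 8.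

Step 7 (depside coupling). The hindered 2,6-disubstituted acid may rearrange to the N-acylurea, or acylate through its own 2-OH, faster than it esterifies the electron-poor phenol. The fallback sets out from 8 and removes the free hydroxyl from the acyl donor. Benzylation (BnBr, K2CO3, DMF, 60 °C) gives methyl 2,4-bis(benzyloxy)-6-propylbenzoate F2, and saponification (KOH, DMSO/H2O, 100 °C) gives 2,4-bis(benzyloxy)-6-propylbenzoic acid F3. Condensation of F3 with 10 through the mixed trifluoroacetic anhydride (TFAA, toluene, rt) gives methyl 4-{[2,4-bis(benzyloxy)-6-propylbenzoyl]oxy}-2-methoxy-6-propylbenzoate F4. Hydrogenolysis of both benzyl ethers (H2, 10% Pd/C, EtOAc) comes back to the route at 13.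

Step 1 (regioselective benzylation). The phloroglucinol phenoxide can be benzylated twice or on ring carbon. The fallback sets out from 1 and replaces phenoxide alkylation by a Mitsunobu redox condensation with benzyl alcohol (PPh3, DIAD, THF, 0 °C to rt). No phenoxide is formed, so C-alkylation is excluded, and only the acidic, non-chelated 4-OH is etherified. It comes back to the route directly at 2; new compounds on the way: none F0.

**Further compounds**
F1 | step 3 | methyl 4-(benzyloxy)-2-hydroxy-6-(1-nitropropyl)benzoate, racemic | COC(=O)c1c(O)cc(OCc2ccccc2)cc1C(CC)[N+](=O)[O-]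
F2 | step 7 | methyl 2,4-bis(benzyloxy)-6-propylbenzoate | COC(=O)c1c(OCc2ccccc2)cc(OCc2ccccc2)cc1CCC
F3 | step 7 | 2,4-bis(benzyloxy)-6-propylbenzoic acid | OC(=O)c1c(OCc2ccccc2)cc(OCc2ccccc2)cc1CCC
F4 | step 7 | methyl 4-{[2,4-bis(benzyloxy)-6-propylbenzoyl]oxy}-2-methoxy-6-propylbenzoate | CCCc1cc(OCc2ccccc2)cc(OCc2ccccc2)c1C(=O)Oc1cc(CCC)c(C(=O)OC)c(OC)c1
F0 | step 1 | none | none
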